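In percent of the G charged, the readings of E level off within minutes in midnight and in autumn, as far as their scatter shows, and the question is where E stops in red.

| flask | G | D | remark | time |
|---|---|---|---|---|
| midnight | 0.30 M | 0.16 M | run made earlier |  |
| autumn | 0.10 M | 0.16 M | run made earlier |  |
| violet | 0.20 M | 0.160 M |  | 2.0 h |
| red | 0.20 M | 0.400 M |  | 2.0 h |

| run | time / min | E / % | X / % |
|---|---|---|---|
| midnight | 3.00 | 14 | 5 |
| midnight | 6.00 | 16 | 3 |
| midnight | 10.0 | 17 | 0 |
| midnight | 15.0 | 19 | 2 |
| midnight | 20.0 | 18 | 0 |
| midnight | 25.0 | 19 | 1 |
| autumn | 3.00 | 18 | 17 |
| autumn | 6.00 | 25 | 4 |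
| autumn | 10.0 | 23 | 0 |
| autumn | 15.0 | 21 | 0 |
| autumn | 20.0 | 23 | 0 |
| autumn | 25.0 | 27 | 0 |

(readings scatter by 2 percentage points)

- which of these holds the largest part of the G at the end of violet (L / X / G / E)
- which of these holds the largest part of the G at the end of red (L / X / G / E)
- how much E is there at the end of red, in percent of the G charged



I place each flask by its charge ratio, the equivalents of D per G: 0.533 in midnight, 1.60 in autumn, 2.00 in red. The late readings of E average 18.7 % in midnight and 23.7 % in autumn. I take E to be made from G and eaten by D, so I expect a hump: E climbs with the ratio at the lean end and falls at the rich end.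

My first chain takes every D through G, so red's ratio should finish G and then E. That is the weak link. The first reading stands at about the same share of the late level, 75.0 % in midnight and 76.1 % in autumn, although the G charges are 0.30 M and 0.10 M. Read as a decay, that gives a life near 2.16 min in midnight, a reading that carries the scatter. I therefore suspect that D, the limiting reagent, also goes by a road that needs no G. I then place red near the top of the hump, and I commit to about 23.7 % of E in red.

The forecast has G largest in violet and L in red, and for red it puts E at 6 % (3 % to 11 %), lower than my figure, on the ground “D is exactly 2 equivalents”.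

Of the four asked about, the flask gives E largest in violet at 21.4 %, L largest in red at 55.5 %, and E 21.0 % in red.

    G + D ⇌ X + Q (K = 0.540, k = 2.80 /M/min)
    G + D → E + Q (k = 1.60 /M/min)
    D + X → L + Q (k = 3.40 /M/min)
    D + E → L + Q (k = 1.80 /M/min)
    2 G → J (k = 0.160 /M/min)
    D → Z (k = 0.170 /min)

Red ends with D at 0 % of its own charge and Z at 0.136 M. The line of E against the charge ratio, through the late readings of autumn and the end of red, carried to a neighbour of red with 0.12 M of G and a ratio of 3.33, gives E of 12.0 %. That neighbour flask gives E of 13.5 %.

The readings stem from a simulated flask for substances that don't exist; scatter was added.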